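**Plan**
1. Retrosynthesis: the five benzyl ethers come off last. The C(=O)–aryl bond of the C1 side chain is cut to an aryl Grignard reagent and a C1 aldehyde whose carbon was a CH2OSi group. C3–H is traced back to C3–OH and C1–H/C2–H to a C1=C2 double bond, giving a tertiary indenol that is cut at C7a–C1 and C2–C3.
2. Enabling feature: C7a and C3a are neighbouring carbons of ring A and hold C1 and C3 of the five-membered ring, and C3 carries an aryl group. C3 can therefore be the carbonyl carbon of a diaryl ketone on C3a and C1–C2 an alkyne, so a metal at C7a forms C7a–C1 and C2–C3 in one operation.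
3. Forward: ring A ketone 8 is made from 5-bromoresorcinol (steps 1–5) and alkyne 11 by Sonogashira coupling (step 6). The five-membered ring, the only ring formed, closes in step 7. Two reductions follow (steps 8, 9), then the aroyl side chain is joined (steps 10–13) and the phenols are freed (step 14).
4. Stereochemistry: the chiral diene on rhodium sets the C3 carbinol (step 7). Its hydroxyl directs H2 to its own face of C1=C2, setting C1 and C2 (step 8). The C3 cation then takes hydride anti to the C2 aryl group (step 9), giving the all-cis (1R,2R,3R) indane.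

Key step: step 7

Assumption: the target is taken exactly as drawn, i.e. the all-cis indane with H-1, H-2 and H-3 on one face (1R,2R,3R); C1 is α to the ketone and cis to the C2 aryl group, so base is avoided once a carbonyl group sits on C1.
Convention: all indene and indane intermediates carry the numbering of the target (C1 side chain, C2 4-oxygenated phenyl, C3 3,5-dioxygenated phenyl, ring A = C3a–C7a with oxygen at C4 and C6); Bn = benzyl, TBS = tert-butyldimethylsilyl.

**Step 1**
Reactants: 1 5-bromoresorcinol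
Product: 2 1-bromo-3,5-bis(benzyloxy)benzene
Conditions: BnBr, K2CO3, DMF, 60 °C
Reagents that add atoms: benzyl bromide, BrCc1ccccc1
Why: Williamson ether synthesis; both phenoxides are alkylated by the benzylic bromide while the aryl bromide is inert.

**Step 2**
Reactants: 2 1-bromo-3,5-bis(benzyloxy)benzene
Product: 4 2-bromo-4,6-bis(benzyloxy)benzaldehyde, via iminium salt 3 (not isolated)
Conditions: POCl3, DMF, 0 → 90 °C; then H2O
Reagents that add atoms: N,N-dimethylformamide, CN(C)C=O; water, O
Why: Vilsmeier–Haack formylation; the chloroiminium ion should attack the position next to bromine (ortho to one benzyloxy group, para to the other), as it does in the corresponding dimethyl ether, and aqueous hydrolysis of iminium salt 3 releases the aldehyde, any isomer formylated between the two ethers being removed by crystallisation.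

**Step 3**
Reactants: 2 1-bromo-3,5-bis(benzyloxy)benzene; 4 2-bromo-4,6-bis(benzyloxy)benzaldehyde
Product: 6 racemic [2-bromo-4,6-bis(benzyloxy)phenyl][3,5-bis(benzyloxy)phenyl]methanol, via 3,5-bis(benzyloxy)phenyllithium 5 (not isolated)
Conditions: 2, n-BuLi, THF, −78 °C; then 4, −78 → 0 °C; then H2O
Reagents that add atoms: none
Why: bromine–lithium exchange followed by 1,2-addition of the aryllithium to the aldehyde, which at −78 °C should be far faster than exchange with the aryl bromide of 4.

**Step 4**
Reactants: 6 racemic [2-bromo-4,6-bis(benzyloxy)phenyl][3,5-bis(benzyloxy)phenyl]methanol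
Product: 7 [2-bromo-4,6-bis(benzyloxy)phenyl][3,5-bis(benzyloxy)phenyl]methanone
Conditions: Dess–Martin periodinane, CH2Cl2, rt
Reagents that add atoms: none
Why: Dess–Martin oxidation of a diarylmethanol to the diaryl ketone; benzyl ethers and the aryl bromide are untouched.

**Step 5**
Reactants: 7 [2-bromo-4,6-bis(benzyloxy)phenyl][3,5-bis(benzyloxy)phenyl]methanone
Product: 8 [2-(4,4,5,5-tetramethyl-1,3,2-dioxaborolan-2-yl)-4,6-bis(benzyloxy)phenyl][3,5-bis(benzyloxy)phenyl]methanone
Conditions: B2pin2, Pd(dppf)Cl2 (cat.), KOAc, 1,4-dioxane, 90 °C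
Reagents that add atoms: bis(pinacolato)diboron, CC1(C)OB(OC1(C)C)B1OC(C)(C)C(C)(C)O1
Why: Miyaura borylation; oxidative addition of the C–Br bond to zerovalent palladium and acetate-assisted transfer of boron is routine for 2-bromoaryl ketones and leaves the ketone and ethers intact.

**Step 6**
Reactants: 9 tert-butyldimethyl(prop-2-yn-1-yloxy)silane; 10 1-(benzyloxy)-4-iodobenzene
Product: 11 {3-[4-(benzyloxy)phenyl]prop-2-yn-1-yloxy}(tert-butyl)dimethylsilane
Conditions: PdCl2(PPh3)2 (cat.), CuI (cat.), Et3N, THF, rt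
Reagents that add atoms: none
Why: Sonogashira coupling of a terminal alkyne with an aryl iodide, which proceeds at room temperature without touching the silyl or benzyl ether.

**Step 7**
Reactants: 8 [2-(pinacolboryl)-4,6-bis(benzyloxy)phenyl][3,5-bis(benzyloxy)phenyl]methanone; 11 {3-[4-(benzyloxy)phenyl]prop-2-yn-1-yloxy}(tert-butyl)dimethylsilane
Product: 12 (3R)-4,6-bis(benzyloxy)-2-[4-(benzyloxy)phenyl]-3-[3,5-bis(benzyloxy)phenyl]-1-[(tert-butyldimethylsilyloxy)methyl]inden-3-ol (tertiary indenol with a C1=C2 double bond)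
Conditions: [RhCl(C2H4)2]2 (2.5 mol %), enantiopure 2,5-diphenylbicyclo[2.2.2]octa-2,5-diene (5.5 mol %), KOH (0.3 equiv, aq.), 1,4-dioxane, 60 °C
Reagents that add atoms: none
Why: The hydroxo complex [Rh(OH)(diene)] takes the C7a aryl group from boron, the aryl–rhodium (monovalent rhodium) adds syn across alkyne 11 so that C7a bonds to the carbon bearing CH2OTBS (C7a–C1) and rhodium sits on the aryl-bearing carbon, and this alkenyl–rhodium adds to the neighbouring diaryl ketone (C2–C3), after which water protonates the rhodium alkoxide and regenerates the hydroxo complex. The closest known reaction is the rhodium-catalysed [3+2] annulation of 2-acylarylboron reagents with internal alkynes to tertiary 1H-inden-1-ols, for which enantioselective versions with chiral diene or bisphosphine ligands exist. The five-membered ring (C7a, C1, C2, C3, C3a) closes by a 5-exo-trig addition of the alkenyl carbon to the exocyclic C=O. The single new stereocentre, C3, is controlled by the chiral diene, which decides the ketone face offered to the alkenyl–rhodium; the ligand antipode that leads to the (R)-carbinol is chosen in a trial run. The step needs regioselective insertion, which the alkyne should secure because rhodium prefers the carbon conjugated to the 4-(benzyloxy)phenyl ring, as in additions to 1-aryl-1-alkynes, while the bulky, weakly coordinating silyl ether cannot draw rhodium to the propargylic carbon, where β-oxygen elimination to an allene would follow. Syn insertion holds the alkenyl–rhodium next to the ketone, so ring closure should outrun a 1,4-rhodium shift or simple protonation.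

**Step 8**
Reactants: 12 (3R)-indenol
Product: 13 (1R,2R,3S)-4,6-bis(benzyloxy)-2-[4-(benzyloxy)phenyl]-3-[3,5-bis(benzyloxy)phenyl]-1-[(tert-butyldimethylsilyloxy)methyl]indan-3-ol (H-1 and H-2 cis to the hydroxyl; the C1 side chain, C2 aryl and C3 aryl mutually cis)
Conditions: [Ir(cod)(PCy3)(py)][B(3,5-(CF3)2C6H3)4] (5–10 mol %), H2 (50 bar), CH2Cl2, rt
Reagents that add atoms: none
Why: hydroxyl-directed hydrogenation with a Crabtree-type cationic iridium catalyst; the tertiary C3 hydroxyl binds iridium and both hydrogens are delivered syn to its face of the tetrasubstituted C1=C2 bond, the face that the C3 aryl group also leaves open, which sets C1 and C2, and benzyl and silyl ethers are inert to the homogeneous catalyst.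

**Step 9**
Reactants: 13 (1R,2R,3S)-indan-3-ol
Product: 14 (1R,2R,3R)-4,6-bis(benzyloxy)-2-[4-(benzyloxy)phenyl]-3-[3,5-bis(benzyloxy)phenyl]-1-[(tert-butyldimethylsilyloxy)methyl]indane (all-cis)
Conditions: Et3SiH, BF3·OEt2, CH2Cl2, −78 → −40 °C
Reagents that add atoms: none
Why: ionic hydrogenation (silane reduction of a benzylic alcohol); BF3 ionises the tertiary alcohol to the C3 cation, stabilised by the ortho and para benzyloxy groups of ring A, and Et3SiH should deliver hydride to the face opposite the C2 aryl group and the C1 side chain, the face the hydroxyl has left, so that the C3 aryl group ends cis to both neighbours, while benzyl and TBS ethers should survive at low temperature.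

**Step 10**
Reactants: 14 all-cis indane TBS ether
Product: 15 {(1R,2R,3R)-4,6-bis(benzyloxy)-2-[4-(benzyloxy)phenyl]-3-[3,5-bis(benzyloxy)phenyl]indan-1-yl}methanol
Conditions: Bu4NF, THF, 0 °C → rt
Reagents that add atoms: none
Why: fluoride-induced cleavage of the silyl ether; no epimerisable centre is present at this stage.

**Step 11**
Reactants: 15 all-cis primary alcohol
Product: 16 (1R,2R,3R)-4,6-bis(benzyloxy)-2-[4-(benzyloxy)phenyl]-3-[3,5-bis(benzyloxy)phenyl]indane-1-carbaldehyde
Conditions: Dess–Martin periodinane, NaHCO3, CH2Cl2, 0 °C; used at once without chromatography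
Reagents that add atoms: none
Why: Dess–Martin oxidation under buffered, non-basic conditions, chosen so that the C1 centre α to the new aldehyde is not equilibrated.

**Step 12**
Reactants: 16 all-cis aldehyde; 17 4-(benzyloxy)phenylmagnesium bromide (commercial solution in THF)
Product: 18 [4-(benzyloxy)phenyl]{(1R,2R,3R)-4,6-bis(benzyloxy)-2-[4-(benzyloxy)phenyl]-3-[3,5-bis(benzyloxy)phenyl]indan-1-yl}methanol (mixture of carbinol epimers)
Conditions: THF, −78 °C; then H2O
Reagents that add atoms: none
Why: Grignard addition to the aldehyde, which at −78 °C should outpace enolisation at C1; the new carbinol centre is formed unselectively and is removed in step 13.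

**Step 13**
Reactants: 18 secondary alcohol (epimer mixture)
Product: 19 [4-(benzyloxy)phenyl]{(1R,2R,3R)-4,6-bis(benzyloxy)-2-[4-(benzyloxy)phenyl]-3-[3,5-bis(benzyloxy)phenyl]indan-1-yl}methanone
Conditions: Dess–Martin periodinane, NaHCO3, CH2Cl2, 0 °C → rt
Reagents that add atoms: none
Why: Dess–Martin oxidation of the benzylic secondary alcohol to the aryl ketone under buffered conditions that should leave the cis C1 centre untouched.

**Step 14**
Reactants: 19 penta-O-benzyl derivative of the target
Product: 20 target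
Conditions: H2 (1 atm), 10% Pd/C, EtOAc–MeOH, rt
Reagents that add atoms: none
Why: hydrogenolysis of the five benzyl aryl ethers on palladium under neutral conditions; the 4-oxygenated aryl ketone is a poor substrate for reduction and the C1 centre meets neither acid nor base.

**Compound list**
1 | 5-bromoresorcinol | Oc1cc(O)cc(Br)c1 | starting material
2 | 1-bromo-3,5-bis(benzyloxy)benzene | Brc1cc(OCc2ccccc2)cc(OCc2ccccc2)c1 | intermediate
3 | N-{[2-bromo-4,6-bis(benzyloxy)phenyl]methylidene}-N-methylmethanaminium dichlorophosphate (iminium salt) | C[N+](C)=Cc1c(OCc2ccccc2)cc(OCc2ccccc2)cc1Br.[O-]P(=O)(Cl)Cl | intermediate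
4 | 2-bromo-4,6-bis(benzyloxy)benzaldehyde | O=Cc1c(OCc2ccccc2)cc(OCc2ccccc2)cc1Br | intermediate
5 | 3,5-bis(benzyloxy)phenyllithium | [Li]c1cc(OCc2ccccc2)cc(OCc2ccccc2)c1 | intermediate
6 | racemic [2-bromo-4,6-bis(benzyloxy)phenyl][3,5-bis(benzyloxy)phenyl]methanol | OC(c1cc(OCc2ccccc2)cc(OCc2ccccc2)c1)c1c(OCc2ccccc2)cc(OCc2ccccc2)cc1Br | intermediate
7 | [2-bromo-4,6-bis(benzyloxy)phenyl][3,5-bis(benzyloxy)phenyl]methanone | O=C(c1cc(OCc2ccccc2)cc(OCc2ccccc2)c1)c1c(OCc2ccccc2)cc(OCc2ccccc2)cc1Br | intermediate
8 | [2-(4,4,5,5-tetramethyl-1,3,2-dioxaborolan-2-yl)-4,6-bis(benzyloxy)phenyl][3,5-bis(benzyloxy)phenyl]methanone | O=C(c1cc(OCc2ccccc2)cc(OCc2ccccc2)c1)c1c(OCc2ccccc2)cc(OCc2ccccc2)cc1B1OC(C)(C)C(C)(C)O1 | intermediate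
9 | tert-butyldimethyl(prop-2-yn-1-yloxy)silane | C#CCO[Si](C)(C)C(C)(C)C | starting material
10 | 1-(benzyloxy)-4-iodobenzene | Ic1ccc(OCc2ccccc2)cc1 | starting material
11 | {3-[4-(benzyloxy)phenyl]prop-2-yn-1-yloxy}(tert-butyl)dimethylsilane | CC(C)(C)[Si](C)(C)OCC#Cc1ccc(OCc2ccccc2)cc1 | intermediate
12 | (3R)-4,6-bis(benzyloxy)-2-[4-(benzyloxy)phenyl]-3-[3,5-bis(benzyloxy)phenyl]-1-[(tert-butyldimethylsilyloxy)methyl]inden-3-ol (target numbering; C1=C2 alkene) | CC(C)(C)[Si](C)(C)OCC1=C(c3ccc(OCc4ccccc4)cc3)[C@](O)(c3cc(OCc4ccccc4)cc(OCc4ccccc4)c3)c2c(OCc3ccccc3)cc(OCc3ccccc3)cc12 | intermediate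
13 | (1R,2R,3S)-4,6-bis(benzyloxy)-2-[4-(benzyloxy)phenyl]-3-[3,5-bis(benzyloxy)phenyl]-1-[(tert-butyldimethylsilyloxy)methyl]indan-3-ol (OH trans to the three cis carbon substituents) | CC(C)(C)[Si](C)(C)OC[C@@H]1[C@H](c3ccc(OCc4ccccc4)cc3)[C@](O)(c3cc(OCc4ccccc4)cc(OCc4ccccc4)c3)c2c(OCc3ccccc3)cc(OCc3ccccc3)cc12 | intermediate
14 | (1R,2R,3R)-4,6-bis(benzyloxy)-2-[4-(benzyloxy)phenyl]-3-[3,5-bis(benzyloxy)phenyl]-1-[(tert-butyldimethylsilyloxy)methyl]indane (all-cis) | CC(C)(C)[Si](C)(C)OC[C@@H]1[C@H](c3ccc(OCc4ccccc4)cc3)[C@H](c3cc(OCc4ccccc4)cc(OCc4ccccc4)c3)c2c(OCc3ccccc3)cc(OCc3ccccc3)cc12 | intermediate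
15 | {(1R,2R,3R)-4,6-bis(benzyloxy)-2-[4-(benzyloxy)phenyl]-3-[3,5-bis(benzyloxy)phenyl]indan-1-yl}methanol | OC[C@@H]1[C@H](c3ccc(OCc4ccccc4)cc3)[C@H](c3cc(OCc4ccccc4)cc(OCc4ccccc4)c3)c2c(OCc3ccccc3)cc(OCc3ccccc3)cc12 | intermediate
16 | (1R,2R,3R)-4,6-bis(benzyloxy)-2-[4-(benzyloxy)phenyl]-3-[3,5-bis(benzyloxy)phenyl]indane-1-carbaldehyde | O=C[C@@H]1[C@H](c3ccc(OCc4ccccc4)cc3)[C@H](c3cc(OCc4ccccc4)cc(OCc4ccccc4)c3)c2c(OCc3ccccc3)cc(OCc3ccccc3)cc12 | intermediate
17 | 4-(benzyloxy)phenylmagnesium bromide | Br[Mg]c1ccc(OCc2ccccc2)cc1 | starting material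
18 | [4-(benzyloxy)phenyl]{(1R,2R,3R)-4,6-bis(benzyloxy)-2-[4-(benzyloxy)phenyl]-3-[3,5-bis(benzyloxy)phenyl]indan-1-yl}methanol, carbinol epimers | OC(c1ccc(OCc2ccccc2)cc1)[C@@H]1[C@H](c3ccc(OCc4ccccc4)cc3)[C@H](c3cc(OCc4ccccc4)cc(OCc4ccccc4)c3)c2c(OCc3ccccc3)cc(OCc3ccccc3)cc12 | intermediate
19 | [4-(benzyloxy)phenyl]{(1R,2R,3R)-4,6-bis(benzyloxy)-2-[4-(benzyloxy)phenyl]-3-[3,5-bis(benzyloxy)phenyl]indan-1-yl}methanone | O=C(c1ccc(OCc2ccccc2)cc1)[C@@H]1[C@H](c3ccc(OCc4ccccc4)cc3)[C@H](c3cc(OCc4ccccc4)cc(OCc4ccccc4)c3)c2c(OCc3ccccc3)cc(OCc3ccccc3)cc12 | intermediate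
20 | (4-hydroxyphenyl)[(1R,2R,3R)-3-(3,5-dihydroxyphenyl)-4,6-dihydroxy-2-(4-hydroxyphenyl)indan-1-yl]methanone | O=C(c1ccc(O)cc1)[C@H]1c2cc(O)cc(O)c2[C@@H](c2cc(O)cc(O)c2)[C@H]1c1ccc(O)cc1 | target

**Step count**
Total: 14 steps. Longest linear sequence: 13 steps (steps 1–5 and 7–14, from 5-bromoresorcinol).

**Steps most likely to fail, with fallbacks**

Step 7. Several processes can defeat the annulation: protodeboronation of 8 outrunning transmetalation, insertion with the reverse regiochemistry followed by β-oxygen elimination, a 1,4-rhodium shift or protonation in place of addition to the hindered ketone, or poor discrimination of the ketone faces. The fallback drops boron and catalyst-controlled induction. It sets out from bromo ketone 7 and alkyne 11, which are combined under reductive nickel catalysis (NiBr2(dppe), Zn powder, MeCN, 80 °C). This known annulation of 2-haloaryl ketones with internal alkynes begins with oxidative addition of the C–Br bond and gives the racemic indenol F1. Separation of the enantiomers by preparative chromatography on a chiral stationary phase returns the route at 12.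

Step 8. The acidic iridium hydride may ionise the tertiary diarylcarbinol, or the catalyst may fail to engage the hindered tetrasubstituted alkene through the crowded tertiary hydroxyl. The fallback moves the anchoring role to the primary hydroxyl and changes the order of events. It sets out from 12, whose silyl ether is cleaved first (Bu4NF, THF) to give the allylic diol F2. The primary allylic hydroxyl then anchors the cationic rhodium catalyst [Rh(nbd)(dppb)]BF4 under H2 (about 70 bar, CH2Cl2), conditions established for tri- and tetrasubstituted allylic alcohols. The lower face stays blocked by the C3 aryl group and two-point binding of both hydroxyls is possible only from the upper face, so the saturated diol F3 should have the C1 and C2 configuration of 13. Silane reduction of F3 as in step 9 (Et3SiH, BF3·OEt2, CH2Cl2, −78 °C) then gives alcohol 15, where the route is rejoined.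

Step 11. The all-cis aldehyde may epimerise at C1 during its formation, handling or the Grignard addition of step 12, since the cis arrangement is the less stable one. The fallback avoids the free aldehyde and any carbanionic reagent. It sets out from alcohol 15, which is oxidised in one flask to the carboxylic acid F4 (TEMPO cat., PhI(OAc)2, MeCN–H2O; the aldehyde appears only as a transient hydrate in weakly acidic medium). The acid is converted into the S-ethyl thioester F5 (EtSH, EDC·HCl, DMAP cat., CH2Cl2, 0 °C). Base-free Liebeskind–Srogl coupling with 4-(benzyloxy)phenylboronic acid (Pd2(dba)3, tri(2-furyl)phosphine, copper thiophene-2-carboxylate Cu(O2CC4H3S), THF, 50 °C) then gives the ketone directly, and the route is rejoined at 19.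

**Further compounds**
F1 | step 7 | racemic 4,6-bis(benzyloxy)-2-[4-(benzyloxy)phenyl]-3-[3,5-bis(benzyloxy)phenyl]-1-[(tert-butyldimethylsilyloxy)methyl]inden-3-ol | CC(C)(C)[Si](C)(C)OCC1=C(c3ccc(OCc4ccccc4)cc3)C(O)(c3cc(OCc4ccccc4)cc(OCc4ccccc4)c3)c2c(OCc3ccccc3)cc(OCc3ccccc3)cc12
F2 | step 8 | (3R)-4,6-bis(benzyloxy)-2-[4-(benzyloxy)phenyl]-3-[3,5-bis(benzyloxy)phenyl]-1-(hydroxymethyl)inden-3-ol | OCC1=C(c3ccc(OCc4ccccc4)cc3)[C@](O)(c3cc(OCc4ccccc4)cc(OCc4ccccc4)c3)c2c(OCc3ccccc3)cc(OCc3ccccc3)cc12
F3 | step 8 | (1R,2R,3S)-4,6-bis(benzyloxy)-2-[4-(benzyloxy)phenyl]-3-[3,5-bis(benzyloxy)phenyl]-1-(hydroxymethyl)indan-3-ol | OC[C@@H]1[C@H](c3ccc(OCc4ccccc4)cc3)[C@](O)(c3cc(OCc4ccccc4)cc(OCc4ccccc4)c3)c2c(OCc3ccccc3)cc(OCc3ccccc3)cc12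
F4 | step 11 | (1R,2R,3R)-4,6-bis(benzyloxy)-2-[4-(benzyloxy)phenyl]-3-[3,5-bis(benzyloxy)phenyl]indane-1-carboxylic acid | OC(=O)[C@@H]1[C@H](c3ccc(OCc4ccccc4)cc3)[C@H](c3cc(OCc4ccccc4)cc(OCc4ccccc4)c3)c2c(OCc3ccccc3)cc(OCc3ccccc3)cc12
F5 | step 11 | S-ethyl (1R,2R,3R)-4,6-bis(benzyloxy)-2-[4-(benzyloxy)phenyl]-3-[3,5-bis(benzyloxy)phenyl]indane-1-carbothioate | CCSC(=O)[C@@H]1[C@H](c3ccc(OCc4ccccc4)cc3)[C@H](c3cc(OCc4ccccc4)cc(OCc4ccccc4)c3)c2c(OCc3ccccc3)cc(OCc3ccccc3)cc12
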